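The plan rests on cutting ring F of the epigallocatechin unit at O1'–C8a' and the interflavan bond at C8'–C4. Ring D carries O1' and the upper C4 on adjacent carbons C8a' and C8', next to the C7' oxygen, which is the signature of an aryne difunctionalisation. In one operation a C8'–C8a' aryne, made from an acyclic fluoroarene, is attacked at C8a' by the C2' alkoxide (ring F closes) and the aryllithium left at C8' is formylated, delivering C4. The precursor is the syn (1R,2R) 1,3-diarylpropan-1-ol with a 2-benzyloxy group, a free benzylic hydroxyl and fluorine ortho to the chain. The upper flavan is then grown from the aldehyde.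

Key step: step 9

Remark: primed locants and rings D, E, F denote the epigallocatechin unit, unprimed locants and rings A, B, C the upper flavan; compound 3 is the trityl ether of (S)-glycidol (its descriptor is R only because the CIP priorities change), and all eight oxygens are carried as benzyl ethers so that one hydrogenolysis ends the route.

Step 1
Reactants: 1 1,3,5-trifluorobenzene
Product: 2 1,3-bis(benzyloxy)-5-fluorobenzene
Conditions: BnOH (2.1 equiv), NaH, NMP, 0 → 80 °C
Reagents that add atoms: benzyl alcohol, OCc1ccccc1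
Why: Two successive SNAr displacements of fluoride by sodium benzyloxide should stop at the bis-ether, because each alkoxy group that replaces a fluorine lowers the activation of the ring (nucleophilic aromatic substitution).

Step 2
Reactants: 2 1,3-bis(benzyloxy)-5-fluorobenzene; 3 (R)-glycidyl trityl ether
Product: 5 (2R)-1-[2,4-bis(benzyloxy)-6-fluorophenyl]-3-(trityloxy)propan-2-ol, via aryllithium 4 (not isolated)
Conditions: n-BuLi, THF, −78 °C, 1 h; 3, BF3·OEt2, −78 °C; H2O
Reagents that add atoms: none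
Why: Directed ortho-lithiation should take place at the position flanked by fluorine and a benzyloxy group, and at −78 °C (below the onset of LiF loss) the aryllithium opens the BF3-activated epoxide at its unsubstituted carbon in an SN2 manner, so the glycidol stereocentre is carried over unchanged.

Step 3
Reactants: 5 (2R)-1-[2,4-bis(benzyloxy)-6-fluorophenyl]-3-(trityloxy)propan-2-ol
Product: 6 1,5-bis(benzyloxy)-2-[(2R)-2-(benzyloxy)-3-(trityloxy)propyl]-3-fluorobenzene
Conditions: NaH, BnBr, Bu4NI (cat.), THF, 0 °C → rt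
Reagents that add atoms: benzyl bromide, BrCc1ccccc1
Why: Williamson etherification of the secondary alkoxide should be clean because a trityl group cannot migrate between oxygens and THF at or below room temperature keeps the alkoxide from displacing the ortho fluorine.

Step 4
Reactants: 6 1,5-bis(benzyloxy)-2-[(2R)-2-(benzyloxy)-3-(trityloxy)propyl]-3-fluorobenzene
Product: 7 (2R)-2-(benzyloxy)-3-[2,4-bis(benzyloxy)-6-fluorophenyl]propan-1-ol
Conditions: TsOH·H2O (cat.), MeOH/CH2Cl2, rt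
Reagents that add atoms: none
Why: Acid-catalysed methanolysis of the trityl ether through the trityl cation should free the primary alcohol selectively, benzyl ethers and the aryl fluoride being inert.

Step 5
Reactants: 7 (2R)-2-(benzyloxy)-3-[2,4-bis(benzyloxy)-6-fluorophenyl]propan-1-ol
Product: 8 (2R)-2-(benzyloxy)-3-[2,4-bis(benzyloxy)-6-fluorophenyl]propanal
Conditions: Dess–Martin periodinane, NaHCO3, CH2Cl2, 0 °C → rt; used crude
Reagents that add atoms: none
Why: Dess–Martin oxidation is non-basic and should give the α-benzyloxy aldehyde without epimerisation of the α centre.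

Step 6
Reactants: 9 5-bromo-1,2,3-trimethoxybenzene
Product: 10 5-bromobenzene-1,2,3-triol
Conditions: BBr3, CH2Cl2, −78 °C → rt; H2O
Reagents that add atoms: none
Why: Lewis acid cleavage of the three aryl methyl ethers (O-demethylation) should leave the aryl bromide untouched.

Step 7
Reactants: 10 5-bromobenzene-1,2,3-triol
Product: 11 5-bromo-1,2,3-tris(benzyloxy)benzene
Conditions: BnBr, K2CO3, DMF, 60 °C, under N2
Reagents that add atoms: benzyl bromide, BrCc1ccccc1
Why: Threefold Williamson O-benzylation of the phenols should proceed normally, exclusion of air protecting the pyrogallol until it is alkylated.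

Step 8
Reactants: 11 5-bromo-1,2,3-tris(benzyloxy)benzene; 8 (2R)-2-(benzyloxy)-3-[2,4-bis(benzyloxy)-6-fluorophenyl]propanal
Product: 13 (1R,2R)-2-(benzyloxy)-3-[2,4-bis(benzyloxy)-6-fluorophenyl]-1-[3,4,5-tris(benzyloxy)phenyl]propan-1-ol, via Grignard reagent 12 (not isolated)
Conditions: 11, Mg, THF, 40 °C; then 8, MgBr2·OEt2, CH2Cl2, −78 °C; H2O
Reagents that add atoms: none
Why: Chelation-controlled Grignard addition (Cram chelate model): magnesium bridges the aldehyde oxygen and the α-benzyloxy oxygen, the aryl group enters anti to the CH2Ar substituent of the five-membered chelate, and the syn (1R,2R) alcohol should result.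

Step 9
Reactants: 13 (1R,2R)-2-(benzyloxy)-3-[2,4-bis(benzyloxy)-6-fluorophenyl]-1-[3,4,5-tris(benzyloxy)phenyl]propan-1-ol; 14 N,N-dimethylformamide
Product: 18 (2R,3R)-3,5,7-tris(benzyloxy)-2-[3,4,5-tris(benzyloxy)phenyl]chromane-8-carbaldehyde (hexa-O-benzyl-8-formyl-(−)-epigallocatechin), via dilithio species 15 (not isolated), via aryne 16 (not isolated), via C8' aryllithium 17 (not isolated)
Conditions: n-BuLi (2.1 equiv), THF, −78 °C, 1 h; −78 → −20 °C; DMF (5 equiv), −78 → 0 °C; H2O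
Reagents that add atoms: none
Why: The first equivalent of n-BuLi makes the C2' lithium alkoxide and the second removes H8', the only ring proton ortho to fluorine and also flanked by the C7' benzyloxy group; on warming, LiF is lost to give the C8'–C8a' aryne, the tethered alkoxide adds to C8a', and the aryllithium left at C8' is formylated by DMF. The closest known reaction type is the anionic benzyne cyclisation, in which an ortho-lithiated fluoroarene collapses to an aryne that is trapped by a tethered lithium alkoxide or amide and the new aryllithium is quenched by an electrophile. Ring F closes in a 6-exo-dig mode, the only size the three-carbon tether permits, since attack at C8' would need a meta-bridged seven-membered ring. No stereocentre is created: the C–O bond is made at the arene carbon, so C2' and C3' keep the syn (1R,2R) arrangement and emerge as the 2,3-cis (2R,3R) pair. Regiochemistry is secured threefold: fluorine has a single ortho hydrogen, the C7' benzyloxy group stabilises the carbanion developing at C8' inductively, and the O3' benzyl ether removes the competing five-membered closure. An alkyllithium is chosen in place of a lithium amide so that no N–H acid is present to protonate C8' before DMF arrives.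

Step 10
Reactants: 18 (2R,3R)-3,5,7-tris(benzyloxy)-2-[3,4,5-tris(benzyloxy)phenyl]chromane-8-carbaldehyde; 19 1-[4-(benzyloxy)phenyl]ethanone
Product: 20 (E)-1-[4-(benzyloxy)phenyl]-3-{(2R,3R)-3,5,7-tris(benzyloxy)-2-[3,4,5-tris(benzyloxy)phenyl]chroman-8-yl}prop-2-en-1-one
Conditions: KOH, EtOH/THF, rt → 40 °C
Reagents that add atoms: none
Why: Claisen–Schmidt condensation of the non-enolisable aldehyde with the acetophenone enolate, followed by E1cB loss of water, should give the conjugated (E)-enone.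

Step 11
Reactants: 21 1-(benzyloxy)-3-bromobenzene
Product: 22 4-(benzyloxy)-2-bromo-1-iodobenzene
Conditions: NIS, TFA (cat.), MeCN, rt
Reagents that add atoms: N-iodosuccinimide, O=C1CCC(=O)N1I
Why: Electrophilic aromatic iodination should go para to the benzyloxy group, the strongest director, which places iodine ortho to bromine.

Step 12
Reactants: 22 4-(benzyloxy)-2-bromo-1-iodobenzene
Product: 24 [4-(benzyloxy)-2-bromophenyl]boronic acid, via Grignard reagent 23 (not isolated)
Conditions: iPrMgCl·LiCl, THF, −20 °C; B(OMe)3, −78 °C → rt; 1 M HCl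
Reagents that add atoms: trimethyl borate, COB(OC)OC; water, O
Why: Iodine–magnesium exchange is much faster than bromine–magnesium exchange, the ortho-bromoaryl Grignard reagent is stable below 0 °C, and borylation followed by hydrolysis should give the boronic acid.

Step 13
Reactants: 20 (E)-1-[4-(benzyloxy)phenyl]-3-{(2R,3R)-3,5,7-tris(benzyloxy)-2-[3,4,5-tris(benzyloxy)phenyl]chroman-8-yl}prop-2-en-1-one; 24 [4-(benzyloxy)-2-bromophenyl]boronic acid
Product: 25 (3S)-3-[4-(benzyloxy)-2-bromophenyl]-1-[4-(benzyloxy)phenyl]-3-{(2R,3R)-3,5,7-tris(benzyloxy)-2-[3,4,5-tris(benzyloxy)phenyl]chroman-8-yl}propan-1-one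
Conditions: [RhCl(C2H4)2]2 (2.5 mol%), (S)-BINAP (6 mol%), KOH (0.5 equiv), 24 (3 equiv), dioxane/H2O 10:1, 60 °C
Reagents that add atoms: none
Why: Hayashi–Miyaura asymmetric 1,4-addition: the aryl group passes from boron to rhodium, the (S)-BINAP complex binds the (E)-enone on its α-si face and inserts it, and hydrolysis of the oxa-π-allyl species should give the ketone with the new centre 3S (the future 4R), the aryl bromide being inert to monovalent rhodium.

Step 14
Reactants: 25 (3S)-3-[4-(benzyloxy)-2-bromophenyl]-1-[4-(benzyloxy)phenyl]-3-{(2R,3R)-3,5,7-tris(benzyloxy)-2-[3,4,5-tris(benzyloxy)phenyl]chroman-8-yl}propan-1-one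
Product: 26 (1S,3S)-3-[4-(benzyloxy)-2-bromophenyl]-1-[4-(benzyloxy)phenyl]-3-{(2R,3R)-3,5,7-tris(benzyloxy)-2-[3,4,5-tris(benzyloxy)phenyl]chroman-8-yl}propan-1-ol
Conditions: (R)-2-methyl-CBS-oxazaborolidine (20 mol%), BH3·SMe2, THF, −20 °C; MeOH
Reagents that add atoms: none
Why: Corey–Bakshi–Shibata reduction: the aryl group is the large substituent of the ketone, so the (R)-catalyst should deliver hydride to give the (1S)-carbinol under catalyst control, independent of the remote C4 centre.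

Step 15
Reactants: 26 (1S,3S)-3-[4-(benzyloxy)-2-bromophenyl]-1-[4-(benzyloxy)phenyl]-3-{(2R,3R)-3,5,7-tris(benzyloxy)-2-[3,4,5-tris(benzyloxy)phenyl]chroman-8-yl}propan-1-ol
Product: 27 (2R,3R)-3,5,7-tris(benzyloxy)-8-{(2S,4R)-7-(benzyloxy)-2-[4-(benzyloxy)phenyl]chroman-4-yl}-2-[3,4,5-tris(benzyloxy)phenyl]chromane
Conditions: CuI (10 mol%), 3,4,7,8-tetramethyl-1,10-phenanthroline (20 mol%), Cs2CO3, toluene, 110 °C
Reagents that add atoms: none
Why: Ullmann-type intramolecular C–O coupling of the secondary alcohol with the ortho bromide closes ring C at O1–C8a; the C2–O bond is not broken, so C2 keeps its configuration and the 2,4-trans (2S,4R) flavan should result.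

Step 16
Reactants: 27 (2R,3R)-3,5,7-tris(benzyloxy)-8-{(2S,4R)-7-(benzyloxy)-2-[4-(benzyloxy)phenyl]chroman-4-yl}-2-[3,4,5-tris(benzyloxy)phenyl]chromane
Product: 28 (2R,3R)-8-[(2S,4R)-7-hydroxy-2-(4-hydroxyphenyl)chroman-4-yl]-2-(3,4,5-trihydroxyphenyl)chromane-3,5,7-triol (CNP0220331.1)
Conditions: H2 (1 atm), Pd(OH)2/C, THF/MeOH, rt
Reagents that add atoms: none
Why: Catalytic hydrogenolysis should cleave all eight benzyl ethers to toluene under neutral conditions without touching the stereocentres or the chroman C–O bonds.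

Compound list

1 | 1,3,5-trifluorobenzene | Fc1cc(F)cc(F)c1 | starting material
2 | 1,3-bis(benzyloxy)-5-fluorobenzene | Fc1cc(OCc2ccccc2)cc(OCc2ccccc2)c1 | intermediate
3 | (R)-glycidyl trityl ether ((2R)-2-[(trityloxy)methyl]oxirane; trityl ether of (S)-glycidol) | C(OC[C@H]1CO1)(c1ccccc1)(c1ccccc1)c1ccccc1 | starting material
4 | [2,4-bis(benzyloxy)-6-fluorophenyl]lithium (not isolated) | [Li]c1c(F)cc(OCc2ccccc2)cc1OCc1ccccc1 | intermediate
5 | (2R)-1-[2,4-bis(benzyloxy)-6-fluorophenyl]-3-(trityloxy)propan-2-ol | c1ccccc1C(c1ccccc1)(c1ccccc1)OC[C@H](O)Cc1c(F)cc(OCc2ccccc2)cc1OCc1ccccc1 | intermediate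
6 | 1,5-bis(benzyloxy)-2-[(2R)-2-(benzyloxy)-3-(trityloxy)propyl]-3-fluorobenzene | c1ccccc1C(c1ccccc1)(c1ccccc1)OC[C@H](OCc1ccccc1)Cc1c(F)cc(OCc2ccccc2)cc1OCc1ccccc1 | intermediate
7 | (2R)-2-(benzyloxy)-3-[2,4-bis(benzyloxy)-6-fluorophenyl]propan-1-ol | OC[C@H](OCc1ccccc1)Cc1c(F)cc(OCc2ccccc2)cc1OCc1ccccc1 | intermediate
8 | (2R)-2-(benzyloxy)-3-[2,4-bis(benzyloxy)-6-fluorophenyl]propanal | O=C[C@H](OCc1ccccc1)Cc1c(F)cc(OCc2ccccc2)cc1OCc1ccccc1 | intermediate
9 | 5-bromo-1,2,3-trimethoxybenzene | COc1cc(Br)cc(OC)c1OC | starting material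
10 | 5-bromobenzene-1,2,3-triol | Oc1cc(Br)cc(O)c1O | intermediate
11 | 5-bromo-1,2,3-tris(benzyloxy)benzene | Brc1cc(OCc2ccccc2)c(OCc2ccccc2)c(OCc2ccccc2)c1 | intermediate
12 | [3,4,5-tris(benzyloxy)phenyl]magnesium bromide (not isolated) | Br[Mg]c1cc(OCc2ccccc2)c(OCc2ccccc2)c(OCc2ccccc2)c1 | intermediate
13 | (1R,2R)-2-(benzyloxy)-3-[2,4-bis(benzyloxy)-6-fluorophenyl]-1-[3,4,5-tris(benzyloxy)phenyl]propan-1-ol | O[C@H](c1cc(OCc2ccccc2)c(OCc2ccccc2)c(OCc2ccccc2)c1)[C@H](OCc1ccccc1)Cc1c(F)cc(OCc2ccccc2)cc1OCc1ccccc1 | intermediate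
14 | N,N-dimethylformamide | CN(C)C=O | starting material
15 | lithium alkoxide of 13 lithiated at C8' (not isolated) | [Li]O[C@H](c1cc(OCc2ccccc2)c(OCc2ccccc2)c(OCc2ccccc2)c1)[C@H](OCc1ccccc1)Cc1c(F)c([Li])c(OCc2ccccc2)cc1OCc1ccccc1 | intermediate
16 | C8'–C8a' aryne bearing the C2' lithium alkoxide (not isolated) | [Li]O[C@H](c1cc(OCc2ccccc2)c(OCc2ccccc2)c(OCc2ccccc2)c1)[C@H](OCc1ccccc1)CC1=C(OCc2ccccc2)C=C(OCc2ccccc2)C#C1 | intermediate
17 | 8-lithio-hexa-O-benzyl-(−)-epigallocatechin (not isolated) | [Li]c1c(OCc2ccccc2)cc(OCc2ccccc2)c2c1O[C@H](c1cc(OCc3ccccc3)c(OCc3ccccc3)c(OCc3ccccc3)c1)[C@H](OCc1ccccc1)C2 | intermediate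
18 | (2R,3R)-3,5,7-tris(benzyloxy)-2-[3,4,5-tris(benzyloxy)phenyl]chromane-8-carbaldehyde | O=Cc1c(OCc2ccccc2)cc(OCc2ccccc2)c2c1O[C@H](c1cc(OCc3ccccc3)c(OCc3ccccc3)c(OCc3ccccc3)c1)[C@H](OCc1ccccc1)C2 | intermediate
19 | 1-[4-(benzyloxy)phenyl]ethanone | CC(=O)c1ccc(OCc2ccccc2)cc1 | starting material
20 | (E)-1-[4-(benzyloxy)phenyl]-3-{(2R,3R)-3,5,7-tris(benzyloxy)-2-[3,4,5-tris(benzyloxy)phenyl]chroman-8-yl}prop-2-en-1-one | O=C(/C=C/c1c(OCc2ccccc2)cc(OCc2ccccc2)c2c1O[C@H](c1cc(OCc3ccccc3)c(OCc3ccccc3)c(OCc3ccccc3)c1)[C@H](OCc1ccccc1)C2)c1ccc(OCc2ccccc2)cc1 | intermediate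
21 | 1-(benzyloxy)-3-bromobenzene | Brc1cccc(OCc2ccccc2)c1 | starting material
22 | 4-(benzyloxy)-2-bromo-1-iodobenzene | Ic1ccc(OCc2ccccc2)cc1Br | intermediate
23 | [4-(benzyloxy)-2-bromophenyl]magnesium chloride (not isolated) | Cl[Mg]c1ccc(OCc2ccccc2)cc1Br | intermediate
24 | [4-(benzyloxy)-2-bromophenyl]boronic acid | OB(O)c1ccc(OCc2ccccc2)cc1Br | intermediate
25 | (3S)-3-[4-(benzyloxy)-2-bromophenyl]-1-[4-(benzyloxy)phenyl]-3-{(2R,3R)-3,5,7-tris(benzyloxy)-2-[3,4,5-tris(benzyloxy)phenyl]chroman-8-yl}propan-1-one | O=C(c1ccc(OCc2ccccc2)cc1)C[C@@H](c1c(OCc2ccccc2)cc(OCc2ccccc2)c2c1O[C@H](c1cc(OCc3ccccc3)c(OCc3ccccc3)c(OCc3ccccc3)c1)[C@H](OCc1ccccc1)C2)c1ccc(OCc2ccccc2)cc1Br | intermediate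
26 | (1S,3S)-3-[4-(benzyloxy)-2-bromophenyl]-1-[4-(benzyloxy)phenyl]-3-{(2R,3R)-3,5,7-tris(benzyloxy)-2-[3,4,5-tris(benzyloxy)phenyl]chroman-8-yl}propan-1-ol | c1ccccc1COc1ccc(cc1)[C@@H](O)C[C@@H](c1c(OCc2ccccc2)cc(OCc2ccccc2)c2c1O[C@H](c1cc(OCc3ccccc3)c(OCc3ccccc3)c(OCc3ccccc3)c1)[C@H](OCc1ccccc1)C2)c1ccc(OCc2ccccc2)cc1Br | intermediate
27 | (2R,3R)-3,5,7-tris(benzyloxy)-8-{(2S,4R)-7-(benzyloxy)-2-[4-(benzyloxy)phenyl]chroman-4-yl}-2-[3,4,5-tris(benzyloxy)phenyl]chromane | c1ccccc1COc1ccc(cc1)[C@@H]1C[C@@H](c2c(OCc3ccccc3)cc(OCc3ccccc3)c3c2O[C@H](c2cc(OCc4ccccc4)c(OCc4ccccc4)c(OCc4ccccc4)c2)[C@H](OCc2ccccc2)C3)c2ccc(OCc3ccccc3)cc2O1 | intermediate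
28 | (2R,3R)-8-[(2S,4R)-7-hydroxy-2-(4-hydroxyphenyl)chroman-4-yl]-2-(3,4,5-trihydroxyphenyl)chromane-3,5,7-triol | Oc1ccc([C@@H]2C[C@@H](c3c(O)cc(O)c4c3O[C@H](c3cc(O)c(O)c(O)c3)[C@H](O)C4)c3ccc(O)cc3O2)cc1 | target

Total step count: 16. Longest linear sequence: 12 steps (steps 1, 2, 3, 4, 5, 8, 9, 10, 13, 14, 15, 16).

Steps most likely to fail

Step 9. The C8' aryllithium may be protonated before DMF arrives, the aryne may be intercepted intermolecularly by residual butyllithium or by another aryllithium, and the benzyl ethers may be metalated on warming. The fallback sets out from 13 and returns at 18, making the same two bonds one after the other. The potassium alkoxide of 13 (KH, DMF, 0 → 60 °C) should displace the fluorine, which is activated by the two meta benzyloxy groups, by intramolecular SNAr with retention at C2' to give hexa-O-benzyl-(−)-epigallocatechin F1. NBS in CH2Cl2 at −20 °C should then brominate the most nucleophilic ring D position to give the 8-bromide F2. Bromine–lithium exchange (n-BuLi, THF, −78 °C) regenerates aryllithium 17, which is formylated with DMF to 18.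

Step 13. Migratory insertion into the hindered, electron-rich enone may be slow enough for protodeboronation of the ortho-bromo boronic acid to win, and facial selectivity may erode. The fallback sets out from 18, bypasses 20 and returns at 25, replacing catalyst control by auxiliary control. Diethylphosphonoacetic acid is coupled to (S)-4-phenyl-1,3-oxazolidin-2-one (PivCl, Et3N; then the N-lithiated oxazolidinone) to give diethyl {2-oxo-2-[(4S)-2-oxo-4-phenyl-1,3-oxazolidin-3-yl]ethyl}phosphonate F3. Horner–Wadsworth–Emmons olefination of 18 under Masamune–Roush conditions (LiCl, iPr2NEt, MeCN) should give the (E)-N-enoyl imide F4. Grignard reagent 23 with CuBr·SMe2 (THF, −40 °C) should add to the magnesium-chelated s-cis enoyl imide anti to the phenyl group of the auxiliary, giving the (3S) adduct F5. Transamination with MeONHMe·HCl and AlMe3 gives the N-methoxy-N-methylamide F6, and [4-(benzyloxy)phenyl]magnesium bromide converts it into 25 (Weinreb ketone synthesis).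

Step 15. C–O bond formation at the hindered secondary alkoxide may be sluggish, so that reduction of the C–Br bond or oxidation of the carbinol to the ketone competes. The fallback sets out from 20 and returns at 27, closing ring C by fluoride displacement instead of metal-catalysed coupling. Commercial [4-(benzyloxy)-2-fluorophenyl]boronic acid is added to 20 under the conditions of step 13 to give the (3S) fluoro ketone F7, and reduction as in step 14 gives the (1S,3S) fluoro alcohol F8. Its potassium alkoxide (KH, DMF, 60–80 °C) should displace the ortho fluorine by intramolecular SNAr, again without breaking the C2–O bond, to give 27.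

Further compounds

F1 | step 9 | (2R,3R)-3,5,7-tris(benzyloxy)-2-[3,4,5-tris(benzyloxy)phenyl]chromane | c1c(OCc2ccccc2)cc(OCc2ccccc2)c2c1O[C@H](c1cc(OCc3ccccc3)c(OCc3ccccc3)c(OCc3ccccc3)c1)[C@H](OCc1ccccc1)C2
F2 | step 9 | (2R,3R)-3,5,7-tris(benzyloxy)-8-bromo-2-[3,4,5-tris(benzyloxy)phenyl]chromane | Brc1c(OCc2ccccc2)cc(OCc2ccccc2)c2c1O[C@H](c1cc(OCc3ccccc3)c(OCc3ccccc3)c(OCc3ccccc3)c1)[C@H](OCc1ccccc1)C2
F3 | step 13 | diethyl {2-oxo-2-[(4S)-2-oxo-4-phenyl-1,3-oxazolidin-3-yl]ethyl}phosphonate | CCOP(=O)(OCC)CC(=O)N1[C@@H](c2ccccc2)COC1=O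
F4 | step 13 | (4S)-4-phenyl-3-[(E)-3-{(2R,3R)-3,5,7-tris(benzyloxy)-2-[3,4,5-tris(benzyloxy)phenyl]chroman-8-yl}prop-2-enoyl]-1,3-oxazolidin-2-one | O=C(/C=C/c1c(OCc2ccccc2)cc(OCc2ccccc2)c2c1O[C@H](c1cc(OCc3ccccc3)c(OCc3ccccc3)c(OCc3ccccc3)c1)[C@H](OCc1ccccc1)C2)N1[C@@H](c2ccccc2)COC1=O
F5 | step 13 | (4S)-3-[(3S)-3-[4-(benzyloxy)-2-bromophenyl]-3-{(2R,3R)-3,5,7-tris(benzyloxy)-2-[3,4,5-tris(benzyloxy)phenyl]chroman-8-yl}propanoyl]-4-phenyl-1,3-oxazolidin-2-one | O=C(C[C@@H](c1c(OCc2ccccc2)cc(OCc2ccccc2)c2c1O[C@H](c1cc(OCc3ccccc3)c(OCc3ccccc3)c(OCc3ccccc3)c1)[C@H](OCc1ccccc1)C2)c1ccc(OCc2ccccc2)cc1Br)N1[C@@H](c2ccccc2)COC1=O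
F6 | step 13 | (3S)-3-[4-(benzyloxy)-2-bromophenyl]-N-methoxy-N-methyl-3-{(2R,3R)-3,5,7-tris(benzyloxy)-2-[3,4,5-tris(benzyloxy)phenyl]chroman-8-yl}propanamide | CON(C)C(=O)C[C@@H](c1c(OCc2ccccc2)cc(OCc2ccccc2)c2c1O[C@H](c1cc(OCc3ccccc3)c(OCc3ccccc3)c(OCc3ccccc3)c1)[C@H](OCc1ccccc1)C2)c1ccc(OCc2ccccc2)cc1Br
F7 | step 15 | (3S)-3-[4-(benzyloxy)-2-fluorophenyl]-1-[4-(benzyloxy)phenyl]-3-{(2R,3R)-3,5,7-tris(benzyloxy)-2-[3,4,5-tris(benzyloxy)phenyl]chroman-8-yl}propan-1-one | O=C(c1ccc(OCc2ccccc2)cc1)C[C@@H](c1c(OCc2ccccc2)cc(OCc2ccccc2)c2c1O[C@H](c1cc(OCc3ccccc3)c(OCc3ccccc3)c(OCc3ccccc3)c1)[C@H](OCc1ccccc1)C2)c1ccc(OCc2ccccc2)cc1F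
F8 | step 15 | (1S,3S)-3-[4-(benzyloxy)-2-fluorophenyl]-1-[4-(benzyloxy)phenyl]-3-{(2R,3R)-3,5,7-tris(benzyloxy)-2-[3,4,5-tris(benzyloxy)phenyl]chroman-8-yl}propan-1-ol | c1ccccc1COc1ccc(cc1)[C@@H](O)C[C@@H](c1c(OCc2ccccc2)cc(OCc2ccccc2)c2c1O[C@H](c1cc(OCc3ccccc3)c(OCc3ccccc3)c(OCc3ccccc3)c1)[C@H](OCc1ccccc1)C2)c1ccc(OCc2ccccc2)cc1F
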